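The target is cut at the benzylic ester C–O bond into an (R,Z)-alkylidenesuccinate half and (S)-[2-isopropenyl-2,3-dihydrobenzofuran-5-yl]methanol; the latter carries the strategy. Its furan-ring C2, bonded to O1 and to the isopropenyl group, is treated as the former C3 of a 2,2-dimethylchroman. Activating the (R)-3-hydroxyl as a triflate lets O1 migrate from the gem-dimethyl carbon to C3 with inversion. In one operation this contracts the pyran ring to the dihydrofuran ring, fixes the C2 stereocentre and releases the alkene by loss of a methyl proton. The precursor is (R)-6-(silyloxymethyl)-2,2-dimethylchroman-3-ol, obtained through Jacobsen epoxidation of the chromene.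

Key step: step 6

Assumption: the stereochemistry is taken as encoded in the target string, i.e. (S) at C2 of the dihydrobenzofuran, (R) at the methyl-bearing carbon and (Z) at the hexylidene double bond (pentyl chain cis to the free carboxyl); tert-butyl (R)-lactate is treated as a catalogue compound.

Step 1
Reactants: 1 methyl 4-hydroxybenzoate; 2 3-chloro-3-methylbut-1-yne
Product: 3 methyl 4-[(2-methylbut-3-yn-2-yl)oxy]benzoate
Conditions: K2CO3, KI (cat.), CuI (cat.), acetone, reflux
Reagents that add atoms: none
Why: Williamson-type O-alkylation of the acidic para-acylphenol with the tertiary propargylic chloride under CuI/KI catalysis is the standard preparation of aryl 1,1-dimethylpropargyl ethers.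

Step 2
Reactants: 3 methyl 4-[(2-methylbut-3-yn-2-yl)oxy]benzoate
Product: 6 methyl 2,2-dimethyl-2H-chromene-6-carboxylate, via ortho-allenylphenol 4 (not isolated), via ortho-quinone methide 5 (not isolated)
Conditions: N,N-diethylaniline, 190 °C
Reagents that add atoms: none
Why: Aromatic propargyl Claisen rearrangement ([3,3]-shift to either of the two equivalent ortho positions) gives allenylphenol 4, which isomerises by 1,5-hydrogen shift to quinone methide 5 and closes by oxa-6π electrocyclisation to the 2H-chromene.

Step 3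
Reactants: 6 methyl 2,2-dimethyl-2H-chromene-6-carboxylate
Product: 7 methyl (3R,4R)-3,4-epoxy-2,2-dimethylchromane-6-carboxylate
Conditions: (R,R)-Jacobsen catalyst, chloro[(R,R)-N,N'-bis(3,5-di-tert-butylsalicylidene)cyclohexane-1,2-diaminato]manganese (trivalent manganese, cat.), aq. NaOCl (pH 11.3), 4-phenylpyridine N-oxide, CH2Cl2, 0 °C
Reagents that add atoms: sodium hypochlorite, [Na+].[O-]Cl
Why: Jacobsen–Katsuki epoxidation: a cis-alkene conjugated to an arene and flanked by a gem-dimethyl group is the ideal substrate class, and the (R,R)-catalyst controls the face of oxygen transfer to give the (3R,4R)-epoxide.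

Step 4
Reactants: 7 methyl (3R,4R)-3,4-epoxy-2,2-dimethylchromane-6-carboxylate
Product: 8 (R)-6-(hydroxymethyl)-2,2-dimethylchroman-3-ol
Conditions: LiAlH4, THF, 0 °C → reflux; Rochelle-salt work-up
Reagents that add atoms: none
Why: Hydride reduction with LiAlH4 turns the ester into the benzylic alcohol and opens the epoxide by SN2 attack at the benzylic C4, C3 being shielded by the quaternary C2, so the C3–O bond and its (R) configuration are not touched.

Step 5
Reactants: 8 (R)-6-(hydroxymethyl)-2,2-dimethylchroman-3-ol
Product: 9 (R)-6-[(tert-butyldiphenylsilyloxy)methyl]-2,2-dimethylchroman-3-ol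
Conditions: TBDPSCl, imidazole, CH2Cl2, 0 °C → rt
Reagents that add atoms: tert-butyl(chloro)diphenylsilane, CC(C)(C)[Si](Cl)(c1ccccc1)c1ccccc1
Why: Silylation with a bulky chlorosilane is selective for the primary benzylic hydroxyl over the secondary hydroxyl next to the gem-dimethyl carbon, and a silyl ether (not the ester) at C6 keeps the ring oxygen electron-rich for the rearrangement.

Step 6
Reactants: 9 (R)-6-[(tert-butyldiphenylsilyloxy)methyl]-2,2-dimethylchroman-3-ol
Product: 12 tert-butyl{[(2S)-2-(prop-1-en-2-yl)-2,3-dihydro-1-benzofuran-5-yl]methoxy}diphenylsilane, via chromanyl triflate 10 (not isolated), via bridged oxiranium triflate 11 (not isolated)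
Conditions: Tf2O, 2,6-di-tert-butyl-4-methylpyridine, CH2Cl2, −78 °C → rt
Reagents that add atoms: none
Why: Tf2O sulfonylates the hindered secondary hydroxyl at low temperature to give triflate 10; on warming, a lone pair of ring oxygen O1 displaces triflate from the rear of C3 (the O1–C2 ring bond lies antiperiplanar to a pseudo-equatorial C3–OTf bond of the half-chair) to give the aryl-bridged oxiranium ion 11, whose tertiary C–O bond breaks as a methyl proton is removed, leaving the isopropenyl group on the new furan carbon. The closest known reaction type is the Wagner–Meerwein-type ring contraction of 2,2-dimethylchroman-3-yl sulfonates to 2-isopropenyl-2,3-dihydrobenzofurans through participation of the ring oxygen. The five-membered ring is not closed end to end: it results from a 3-exo-tet closure of O1 onto C3 followed by cleavage of the old O1–CMe2 bond, a net 1,2-shift of oxygen that takes one carbon out of the pyran ring. The new C2 stereocentre is under substrate control, because the backside displacement is stereospecific and turns the (R)-carbinol carbon into the (S) centre with the enantiopurity set in step 3. The step needs oxygen migration to outrun methyl or hydride shift, elimination towards C4 and proton loss from the ring carbon; this should be secured by the oxygen-antiperiplanar leaving group, the tertiary site of oxiranium opening, the electron-rich para-alkyl aryl oxygen, and a hindered non-nucleophilic base with a non-nucleophilic counter-ion, so that the cationic carbon is not trapped and the six methyl protons are the accessible ones.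

Step 7
Reactants: 12 tert-butyl{[(2S)-2-(prop-1-en-2-yl)-2,3-dihydro-1-benzofuran-5-yl]methoxy}diphenylsilane
Product: 13 (S)-[2-(prop-1-en-2-yl)-2,3-dihydrobenzofuran-5-yl]methanol
Conditions: TBAF, THF, 0 °C → rt
Reagents that add atoms: none
Why: Fluoride-mediated silyl ether cleavage frees the primary alcohol, and the dihydrobenzofuran, its non-acidic C2 stereocentre and the alkene are inert to TBAF.

Step 8
Reactants: 14 allyl bromoacetate; 15 diphenyl phosphite
Product: 16 allyl 2-(diphenoxyphosphoryl)acetate
Conditions: Et3N, CH2Cl2, 0 °C → rt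
Reagents that add atoms: none
Why: Michaelis–Becker-type P-alkylation: the phosphite, deprotonated by Et3N, displaces bromide from the primary α-bromo ester, the usual way to diaryl phosphonoacetates for Z-selective olefination.

Step 9
Reactants: 17 tert-butyl (R)-lactate
Product: 18 tert-butyl (R)-2-[(trifluoromethanesulfonyl)oxy]propanoate
Conditions: Tf2O, 2,6-lutidine, CH2Cl2, −78 → 0 °C; used at once
Reagents that add atoms: trifluoromethanesulfonic anhydride, O=S(=O)(OS(=O)(=O)C(F)(F)F)C(F)(F)F
Why: O-Sulfonylation of the secondary alcohol does not touch the C–O bond, so the (R) configuration is retained and the carbon is set up for clean SN2 displacement.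

Step 10
Reactants: 16 allyl 2-(diphenoxyphosphoryl)acetate; 18 tert-butyl (R)-2-[(trifluoromethanesulfonyl)oxy]propanoate
Product: 19 1-allyl 4-tert-butyl (3S)-2-(diphenoxyphosphoryl)-3-methylbutanedioate (mixture of epimers at C2)
Conditions: NaH, THF, 0 °C; then 18, −20 °C → rt
Reagents that add atoms: none
Why: SN2 C-alkylation of the stabilised phosphonate carbanion by the α-triflyloxy ester (the displacement well known for malonates) inverts the lactate carbon and so sets the methyl-bearing centre; the descriptor reads (3S) only because the phosphorus-bearing carbon outranks the ester carbon, and the same arrangement becomes (R) in 21.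

Step 11
Reactants: 19 1-allyl 4-tert-butyl (3S)-2-(diphenoxyphosphoryl)-3-methylbutanedioate; 20 hexanal
Product: 21 1-allyl 4-tert-butyl (2Z,3R)-2-hexylidene-3-methylbutanedioate
Conditions: NaH (1.0 equiv), THF, 0 °C; then hexanal, −78 → 0 °C
Reagents that add atoms: none
Why: Z-selective Horner–Wadsworth–Emmons olefination with a diaryl phosphonate: fast, irreversible collapse of the kinetically favoured adduct places the pentyl chain cis to the allyl ester, while the methyl-bearing centre is untouched because the single equivalent of base is consumed by the far more acidic P–C–H site and the by-product is non-basic diphenyl phosphate.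

Step 12
Reactants: 21 1-allyl 4-tert-butyl (2Z,3R)-2-hexylidene-3-methylbutanedioate
Product: 22 (2R,3Z)-2-methyl-3-[(prop-2-en-1-yloxy)carbonyl]non-3-enoic acid
Conditions: CF3CO2H, CH2Cl2, 0 °C → rt
Reagents that add atoms: none
Why: Acidolysis of the tert-butyl ester (E1 loss of 2-methylpropene) frees only the saturated carboxyl, the allyl ester and the electron-poor alkene being inert to CF3CO2H, and the base-sensitive stereocentre sees no base.

Step 13
Reactants: 13 (S)-[2-(prop-1-en-2-yl)-2,3-dihydrobenzofuran-5-yl]methanol; 22 (2R,3Z)-2-methyl-3-[(prop-2-en-1-yloxy)carbonyl]non-3-enoic acid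
Product: 23 1-allyl 4-{[(2S)-2-(prop-1-en-2-yl)-2,3-dihydro-1-benzofuran-5-yl]methyl} (2Z,3R)-2-hexylidene-3-methylbutanedioate
Conditions: PPh3, DIAD, THF, 0 °C → rt
Reagents that add atoms: none
Why: Mitsunobu esterification: PPh3/DIAD activate the primary benzylic hydroxyl of 13 for displacement by the carboxylate of 22, so the acid is never turned into an acylating agent and its α-stereocentre and Z-alkene should pass unchanged (the carbinol carbon is a CH2 group, so no centre is formed or inverted).

Step 14
Reactants: 23 1-allyl 4-{[(2S)-2-(prop-1-en-2-yl)-2,3-dihydro-1-benzofuran-5-yl]methyl} (2Z,3R)-2-hexylidene-3-methylbutanedioate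
Product: 25 (Z)-2-[(R)-1-{[(S)-2-(prop-1-en-2-yl)-2,3-dihydrobenzofuran-5-yl]methoxy}-1-oxopropan-2-yl]oct-2-enoic acid (target), via phenylsilyl ester 24 (not isolated)
Conditions: Pd(PPh3)4 (zerovalent palladium, cat.), PhSiH3, CH2Cl2, rt; aqueous work-up
Reagents that add atoms: none
Why: Tsuji–Trost-type deallylation: zerovalent palladium ionises only the primary allyl ester, PhSiH3 reduces the π-allyl unit to propene and gives silyl ester 24, which hydrolyses on work-up, so the epimerisable centre, the Z-alkene, the benzylic ester and the hindered allylic aryl ether see neither acid nor base.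

Compound list

1 | methyl 4-hydroxybenzoate | COC(=O)c1ccc(O)cc1 | starting material
2 | 3-chloro-3-methylbut-1-yne | CC(C)(Cl)C#C | starting material
3 | methyl 4-[(2-methylbut-3-yn-2-yl)oxy]benzoate | COC(=O)c1ccc(OC(C)(C)C#C)cc1 | intermediate
4 | methyl 4-hydroxy-3-(3-methylbuta-1,2-dien-1-yl)benzoate (ortho-allenylphenol) | COC(=O)c1ccc(O)c(C=C=C(C)C)c1 | intermediate
5 | methyl 3-(3-methylbut-2-en-1-ylidene)-4-oxocyclohexa-1,5-diene-1-carboxylate (ortho-quinone methide) | COC(=O)C1=CC(=CC=C(C)C)C(=O)C=C1 | intermediate
6 | methyl 2,2-dimethyl-2H-chromene-6-carboxylate | COC(=O)c1ccc2OC(C)(C)C=Cc2c1 | intermediate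
7 | methyl (3R,4R)-3,4-epoxy-2,2-dimethylchromane-6-carboxylate | CC1(C)[C@@H]2O[C@@H]2c2cc(C(=O)OC)ccc2O1 | intermediate
8 | (R)-6-(hydroxymethyl)-2,2-dimethylchroman-3-ol | CC1(C)[C@H](O)Cc2cc(CO)ccc2O1 | intermediate
9 | (R)-6-[(tert-butyldiphenylsilyloxy)methyl]-2,2-dimethylchroman-3-ol | CC1(C)[C@H](O)Cc2cc(CO[Si](c3ccccc3)(c3ccccc3)C(C)(C)C)ccc2O1 | intermediate
10 | (R)-6-[(tert-butyldiphenylsilyloxy)methyl]-2,2-dimethylchroman-3-yl trifluoromethanesulfonate | CC1(C)[C@H](OS(=O)(=O)C(F)(F)F)Cc2cc(CO[Si](c3ccccc3)(c3ccccc3)C(C)(C)C)ccc2O1 | intermediate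
11 | aryl-bridged oxiranium triflate (O1 bonded to the aryl carbon, to the former C3 and to the CMe2 carbon) | CC1(C)[C@@H]2Cc3cc(CO[Si](c4ccccc4)(c4ccccc4)C(C)(C)C)ccc3[O+]12.[O-]S(=O)(=O)C(F)(F)F | intermediate
12 | tert-butyl{[(2S)-2-(prop-1-en-2-yl)-2,3-dihydro-1-benzofuran-5-yl]methoxy}diphenylsilane | C=C(C)[C@@H]1Cc2cc(CO[Si](c3ccccc3)(c3ccccc3)C(C)(C)C)ccc2O1 | intermediate
13 | (S)-[2-(prop-1-en-2-yl)-2,3-dihydrobenzofuran-5-yl]methanol | C=C(C)[C@@H]1Cc2cc(CO)ccc2O1 | intermediate
14 | allyl bromoacetate | C=CCOC(=O)CBr | starting material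
15 | diphenyl phosphite | O=[PH](Oc1ccccc1)Oc1ccccc1 | starting material
16 | allyl 2-(diphenoxyphosphoryl)acetate | C=CCOC(=O)CP(=O)(Oc1ccccc1)Oc1ccccc1 | intermediate
17 | tert-butyl (R)-lactate | CC(C)(C)OC(=O)[C@@H](C)O | starting material
18 | tert-butyl (R)-2-[(trifluoromethanesulfonyl)oxy]propanoate | CC(C)(C)OC(=O)[C@@H](C)OS(=O)(=O)C(F)(F)F | intermediate
19 | 1-allyl 4-tert-butyl (3S)-2-(diphenoxyphosphoryl)-3-methylbutanedioate (C2 epimers) | CC(C)(C)OC(=O)[C@H](C)C(P(=O)(Oc1ccccc1)Oc1ccccc1)C(=O)OCC=C | intermediate
20 | hexanal | CCCCCC=O | starting material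
21 | 1-allyl 4-tert-butyl (2Z,3R)-2-hexylidene-3-methylbutanedioate | CC(C)(C)OC(=O)[C@H](C)/C(=C/CCCCC)C(=O)OCC=C | intermediate
22 | (2R,3Z)-2-methyl-3-[(prop-2-en-1-yloxy)carbonyl]non-3-enoic acid | OC(=O)[C@H](C)/C(=C/CCCCC)C(=O)OCC=C | intermediate
23 | 1-allyl 4-{[(2S)-2-(prop-1-en-2-yl)-2,3-dihydro-1-benzofuran-5-yl]methyl} (2Z,3R)-2-hexylidene-3-methylbutanedioate | C=C(C)[C@@H]1Cc2cc(COC(=O)[C@H](C)/C(=C/CCCCC)C(=O)OCC=C)ccc2O1 | intermediate
24 | phenylsilyl ester of the target acid | C=C(C)[C@@H]1Cc2cc(COC(=O)[C@H](C)/C(=C/CCCCC)C(=O)O[SiH2]c3ccccc3)ccc2O1 | intermediate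
25 | (Z)-2-[(R)-1-{[(S)-2-(prop-1-en-2-yl)-2,3-dihydrobenzofuran-5-yl]methoxy}-1-oxopropan-2-yl]oct-2-enoic acid | C=C(C)[C@@H]1Cc2cc(COC(=O)[C@H](C)/C(=C/CCCCC)C(=O)O)ccc2O1 | target

Total step count: 14. Longest linear sequence: 9 steps (steps 1–7, 13 and 14); the acid half (steps 8–12) is made in parallel.

Steps most likely to fail

1. Step 6 (key step). What may go wrong: methyl migration to an oxygen-stabilised cation, elimination towards C4, proton loss at the ring carbon followed by aromatisation, or ionisation to an open cation with loss of enantiopurity. The fallback replaces the rearrangement by cyclisation of a phenoxide onto a chiral epoxide and a late dehydration; it sets out from 3 and comes back at 13. Semihydrogenation of 3 (H2, Pd on CaCO3 poisoned with Pb(OAc)2, quinoline) should give methyl 4-[(2-methylbut-3-en-2-yl)oxy]benzoate F1. Aromatic Claisen rearrangement (N,N-diethylaniline, 150 °C) should give methyl 4-hydroxy-3-(3-methylbut-2-en-1-yl)benzoate F2, and TBSCl/imidazole methyl 4-[(tert-butyldimethylsilyl)oxy]-3-(3-methylbut-2-en-1-yl)benzoate F3. Shi epoxidation (D-fructose-derived ketone, KHSO5, K2CO3, MeCN/dimethoxymethane/water, 0 °C) should give methyl 4-[(tert-butyldimethylsilyl)oxy]-3-{[(2R)-3,3-dimethyloxiran-2-yl]methyl}benzoate F4. TBAF then frees the phenoxide, which opens the epoxide 5-exo at the secondary carbon with inversion to methyl (S)-2-(2-hydroxypropan-2-yl)-2,3-dihydrobenzofuran-5-carboxylate F5. Dehydration of the tertiary alcohol (SOCl2, pyridine, 0 °C) should give methyl (S)-2-(prop-1-en-2-yl)-2,3-dihydrobenzofuran-5-carboxylate F6, and i-Bu2AlH (CH2Cl2, −78 °C) reduces the ester to 13.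

2. Step 11. What may go wrong: insufficient Z selectivity or sluggish carbonyl addition of the fully substituted, branched phosphonate carbanion (with competing aldehyde self-condensation), or base-induced epimerisation next to the new alkene. The fallback olefinates an unbranched phosphonate and introduces the methyl group afterwards under auxiliary control; it sets out from 16, comes back at 22, and also bypasses the triflate displacement of step 10. Alkylation of the sodium salt of 16 with tert-butyl bromoacetate should give 1-allyl 4-tert-butyl 2-(diphenoxyphosphoryl)butanedioate F7. The same Z-selective olefination with hexanal (20) should give 1-allyl 4-tert-butyl (2Z)-2-hexylidenebutanedioate F8, and CF3CO2H then gives (3Z)-3-[(allyloxy)carbonyl]non-3-enoic acid F9. Acylation of lithiated (R)-4-benzyloxazolidin-2-one with the mixed pivalic anhydride of F9 should give allyl (2Z)-2-{2-[(4R)-4-benzyl-2-oxo-1,3-oxazolidin-3-yl]-2-oxoethyl}oct-2-enoate F10. Evans methylation (NaN(SiMe3)2, MeI, THF, −78 °C) on the face opposite the benzyl group should give allyl (2Z)-2-{(2R)-1-[(4R)-4-benzyl-2-oxo-1,3-oxazolidin-3-yl]-1-oxopropan-2-yl}oct-2-enoate F11. LiOH/H2O2 (THF/water, 0 °C) removes the auxiliary to give 22.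

3. Step 14. What may go wrong: ionisation of the allylic C2–O1 aryl ether of the dihydrobenzofuran by zerovalent palladium (ring opening or racemisation), or double-bond migration or epimerisation in the alkylidenesuccinate during deprotection of the fully assembled molecule. The fallback removes the allyl group before the two halves meet and joins them by regioselective anhydride opening, so that no protecting group is left at the end; it sets out from 22 and 13, comes back at 25, and replaces steps 13 and 14. Deallylation of 22 alone (Pd(PPh3)4, PhSiH3, CH2Cl2) should give (2Z,3R)-2-hexylidene-3-methylbutanedioic acid F12. Dehydration with N,N'-dicyclohexylcarbodiimide (CH2Cl2, 0 °C) should give (3Z,4R)-3-hexylidene-4-methyloxolane-2,5-dione F13. Base-free alcoholysis with 13 (CH2Cl2, rt → 40 °C), which for itaconic-type anhydrides takes place at the non-conjugated carbonyl, should give 25 directly.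

Further compounds

F1 | step 6 | methyl 4-[(2-methylbut-3-en-2-yl)oxy]benzoate | COC(=O)c1ccc(OC(C)(C)C=C)cc1
F2 | step 6 | methyl 4-hydroxy-3-(3-methylbut-2-en-1-yl)benzoate | COC(=O)c1ccc(O)c(CC=C(C)C)c1
F3 | step 6 | methyl 4-[(tert-butyldimethylsilyl)oxy]-3-(3-methylbut-2-en-1-yl)benzoate | COC(=O)c1ccc(O[Si](C)(C)C(C)(C)C)c(CC=C(C)C)c1
F4 | step 6 | methyl 4-[(tert-butyldimethylsilyl)oxy]-3-{[(2R)-3,3-dimethyloxiran-2-yl]methyl}benzoate | COC(=O)c1ccc(O[Si](C)(C)C(C)(C)C)c(C[C@H]2OC2(C)C)c1
F5 | step 6 | methyl (S)-2-(2-hydroxypropan-2-yl)-2,3-dihydrobenzofuran-5-carboxylate | CC(C)(O)[C@@H]1Cc2cc(C(=O)OC)ccc2O1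
F6 | step 6 | methyl (S)-2-(prop-1-en-2-yl)-2,3-dihydrobenzofuran-5-carboxylate | C=C(C)[C@@H]1Cc2cc(C(=O)OC)ccc2O1
F7 | step 11 | 1-allyl 4-tert-butyl 2-(diphenoxyphosphoryl)butanedioate | C=CCOC(=O)C(CC(=O)OC(C)(C)C)P(=O)(Oc1ccccc1)Oc1ccccc1
F8 | step 11 | 1-allyl 4-tert-butyl (2Z)-2-hexylidenebutanedioate | CCCCC/C=C(/CC(=O)OC(C)(C)C)C(=O)OCC=C
F9 | step 11 | (3Z)-3-[(allyloxy)carbonyl]non-3-enoic acid | CCCCC/C=C(/CC(=O)O)C(=O)OCC=C
F10 | step 11 | allyl (2Z)-2-{2-[(4R)-4-benzyl-2-oxo-1,3-oxazolidin-3-yl]-2-oxoethyl}oct-2-enoate | CCCCC/C=C(/CC(=O)N1[C@H](Cc2ccccc2)COC1=O)C(=O)OCC=C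
F11 | step 11 | allyl (2Z)-2-{(2R)-1-[(4R)-4-benzyl-2-oxo-1,3-oxazolidin-3-yl]-1-oxopropan-2-yl}oct-2-enoate | CCCCC/C=C(/[C@@H](C)C(=O)N1[C@H](Cc2ccccc2)COC1=O)C(=O)OCC=C
F12 | step 14 | (2Z,3R)-2-hexylidene-3-methylbutanedioic acid | OC(=O)[C@H](C)/C(=C/CCCCC)C(=O)O
F13 | step 14 | (3Z,4R)-3-hexylidene-4-methyloxolane-2,5-dione | CCCCC/C=C1/[C@@H](C)C(=O)OC1=O
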